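**Assumption:** the target SMILES has no stereocentre or stereogenic double bond. Barbatolic acid is achiral, so the single-enantiomer requirement is met trivially and no step needs stereocontrol.

## Retrosynthetic overview
1. Barbatolic acid 12 comes from allyl ester 11 by Pd(0) deallylation. Ester 11 comes from bis-resorcylate 9 by installing both CHO groups at once in a two-fold Ti-chelate-directed C3 formylation.
2. Key step: 9 comes from the acyclic bis-ynoate 5 plus two equivalents of dimedone-derived diene 8, through a double Diels–Alder/retro-Diels–Alder (Alder–Rickert) benzannulation.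
3. The usual disconnection (aryl acid plus benzylic alcohol or halide) is avoided. The "benzyl ester" C–O bond is made earlier as a simple propargyl ester, where the phthalide collapse that troubles ring-B hydroxy-esters cannot occur.
4. Bis-ynoate 5 comes from but-2-ynoic acid 4 and allyl 4-hydroxybut-2-ynoate 3.
5. Ring order: both benzene rings form in one pot in step 4. Ring B forms first (the more electrophilic 4-acyloxy-ynoate), then ring A (the tetrolate).

## Route

**Step 1**
Reactants: 1, 4-hydroxybut-2-ynoic acid; 2, allyl bromide
Product: 3, allyl 4-hydroxybut-2-ynoate
Conditions: KHCO3 (1.2 equiv), allyl bromide (1.3 equiv), DMF, rt, 16 h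
Reagents that add atoms: allyl bromide (2), C=CCBr
Why: Carboxylate SN2 O-alkylation, in which bicarbonate ionises only the strongly acidic ynoic acid, so it is esterified selectively while the propargylic OH and the base-sensitive ynoate are untouched.

**Step 2**
Reactants: 3, allyl 4-hydroxybut-2-ynoate; 4, but-2-ynoic acid (tetrolic acid)
Product: 5, allyl 4-(but-2-ynoyloxy)but-2-ynoate (acyclic bis-ynoate)
Conditions: 4 (1.2 equiv), DCC (1.2 equiv), DMAP (5 mol %), CH2Cl2, –20 to 0 °C
Reagents that add atoms: but-2-ynoic acid (4), CC#CC(=O)O
Why: Steglich esterification of an unhindered primary propargylic alcohol, where low temperature and minimal DMAP suppress ynoate-to-allenoate isomerisation, and this sets the future ArCO–O–CH2Ar linkage before any ring exists.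

**Step 3**
Reactants: 6, dimedone (5,5-dimethylcyclohexane-1,3-dione); 7, trimethylsilyl triflate
Product: 8, 5,5-dimethyl-1,3-bis(trimethylsilyloxy)cyclohexa-1,3-diene
Conditions: TMSOTf (2.3 equiv), Et3N (2.6 equiv), Et2O, 0 °C to rt; decant from Et3NH·OTf, bulb-to-bulb distil, use at once
Reagents that add atoms: TMSOTf (7), C[Si](C)(C)OS(=O)(=O)C(F)(F)F
Why: Soft double enol silylation, in which the intermediate symmetrical 1,3-bis(silyloxy)allyl cation can only lose a proton from one of two equivalent CH2 groups, so 8 is the sole diene possible.

**Step 4 (key step)**
Reactants: 5, bis-ynoate; 8, bis(silyloxy)diene (6 equiv)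
Product: 9, allyl 2,4-dihydroxy-6-{[(2,4-dihydroxy-6-methylbenzoyl)oxy]methyl}benzoate
Conditions: neat, BHT (cat.), base-washed sealed tube, Ar, 150 °C, 36–48 h (–2 isobutene); then 1 M HCl/THF, rt, 30 min
Reagents that add atoms: diene 8, CC1(C)CC(O[Si](C)(C)C)=CC(O[Si](C)(C)C)=C1 (each equivalent delivers a C4H2O2 unit; the aqueous acid supplies only H)
Why: Two-fold Diels–Alder/retro-Diels–Alder (Alder–Rickert) benzannulation, established for β-alkyl ynoates with this diene: the nucleophilic CH terminus of 8 bonds to each ynoate β-carbon and the C(OTMS) terminus to the α-carbon, then isobutene extrusion aromatises each adduct so every ester carbon sits between OH and CH3 or CH2O (orsellinate pattern), with no stereocentres surviving.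

**Step 5**
Reactants: 9, bis-resorcylate; 10, dichloromethyl methyl ether
Product: 11, allyl 3-formyl-6-{[(3-formyl-2,4-dihydroxy-6-methylbenzoyl)oxy]methyl}-2,4-dihydroxybenzoate (allyl barbatolate)
Conditions: TiCl4 (10 equiv), Cl2CHOMe (5 equiv), CH2Cl2, –20 to 0 °C, 2 h; then ice-cold 2 M HCl, 1 h
Reagents that add atoms: dichloromethyl methyl ether (10), COC(Cl)Cl (formyl carbon); water, O (formyl oxygen on hydrolysis)
Why: Double Rieche formylation under Ti(IV) chelate control, in which each ring is a salicylate whose 2-O/C=O titanium chelate directs the electrophile ortho to the chelated oxygen (C3, between the two oxygens), as in the orsellinate-to-haematommate conversion, and the first CHO deactivates each ring against over-reaction.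

**Step 6**
Reactants: 11, allyl barbatolate
Product: 12, barbatolic acid
Conditions: Pd(PPh3)4 (5 mol %), sodium p-toluenesulfinate (1.2 equiv), THF/MeOH, rt, 1 h; then cold 1 M HCl, crystallise from acetone
Reagents that add atoms: none
Why: Tsuji–Trost-type Pd(0) deallylation, in which only the allyl ester ionises to a π-allyl complex that the soft sulfinate traps irreversibly, while the internal electron-poor benzylic ester, the H-bonded aldehydes and the phenols survive these near-neutral room-temperature conditions, which also disfavour phthalide formation.

## Compound list
1 | 4-hydroxybut-2-ynoic acid | OCC#CC(=O)O | starting material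
2 | allyl bromide | C=CCBr | starting material
3 | allyl 4-hydroxybut-2-ynoate | OCC#CC(=O)OCC=C | intermediate
4 | but-2-ynoic acid | CC#CC(=O)O | starting material
5 | allyl 4-(but-2-ynoyloxy)but-2-ynoate | CC#CC(=O)OCC#CC(=O)OCC=C | intermediate
6 | dimedone | CC1(C)CC(=O)CC(=O)C1 | starting material
7 | trimethylsilyl triflate | C[Si](C)(C)OS(=O)(=O)C(F)(F)F | starting material
8 | 5,5-dimethyl-1,3-bis(trimethylsilyloxy)cyclohexa-1,3-diene | CC1(C)CC(O[Si](C)(C)C)=CC(O[Si](C)(C)C)=C1 | intermediate
9 | allyl 2,4-dihydroxy-6-{[(2,4-dihydroxy-6-methylbenzoyl)oxy]methyl}benzoate | Cc1cc(O)cc(O)c1C(=O)OCc1cc(O)cc(O)c1C(=O)OCC=C | intermediate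
10 | dichloromethyl methyl ether | COC(Cl)Cl | starting material
11 | allyl barbatolate | Cc1cc(O)c(C=O)c(O)c1C(=O)OCc1cc(O)c(C=O)c(O)c1C(=O)OCC=C | intermediate
12 | barbatolic acid (achiral) | Cc1cc(O)c(C=O)c(O)c1C(=O)OCc1cc(O)c(C=O)c(O)c1C(=O)O | target

## Step count
- **Total steps:** 6
- **Longest linear sequence:** 5 (steps 1, 2, 4, 5, 6)

## Three steps most likely to fail
1. **Step 4 (double Alder–Rickert).**
   - Risk: the tetrolate alkyne is the slow dienophile, and long heating may degrade the propargylic ester or the diene before the second cycloaddition finishes.
   - Fallback: give up simultaneous ring construction. Convert 3 to allyl 4-bromobut-2-ynoate (MsCl, then LiBr) and run a single cycloaddition with 8 on this activated alkyne to obtain the ring-B benzylic bromide. Bring in ring A as the carboxylate of commercial orsellinic acid (KHCO3, DMF, SN2), then desilylate to rejoin the route at 9.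
2. **Step 5 (double C3 formylation).**
   - Risk: any C5 leakage is compounded over two rings. TiCl4 could also trigger ester-assisted loss of the ring-A carboxylate (phthalide formation) or attack on the allyl alkene.
   - Fallback: carry the C3 carbon in with the diene. Use the bis-silyl dienol ether of commercial 2,5,5-trimethylcyclohexane-1,3-dione in step 4 to obtain the bis(3-methyl) resorcylate. Then oxidise only the 3-methyl groups, which are ortho to two OH groups and can react via an o-quinone methide, to CHO with DDQ in aqueous dioxane. The 6-methyl group is meta to both OH groups and should stay inert.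
3. **Step 6 (deallylation).**
   - Risk: phenol O-allylation, Pd binding by the polyphenol, or displacement of haematommate by the liberated carboxylate to give the phthalide.
   - Fallback: change the carboxyl mask from step 1 onwards. Esterify 1 with 2-(trimethylsilyl)ethanol and release the acid at the end by TFA-triggered fragmentation. This is metal-free and generates neither a π-allyl electrophile nor a free carboxylate nucleophile.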